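**Retrosynthetic overview**
1. Last bond: C7'–C8' (alkenyl carbon to the lactone CH2), made by a Ni-catalysed radical cross-electrophile coupling of an unprotected vinyl-bromide cyclohexenone core with a bromomethyl lactone.
2. Lactone: taken from the chiral pool as (S)-5-(hydroxymethyl)butyrolactone, then trans α-methylation and OTBS→Br; this ring is bought, not formed.
3. Core: cis-selective ketone reduction and ketal hydrolysis of a trans-5,6-disubstituted ketone, itself from Cu-catalysed asymmetric methyl conjugate addition to a quinone monoketal with in-situ enolate allylation by a C9 dibromide.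
4. Quinone monoketal from catechol (O-methylation, ortho-hydroxylation, oxidative dearomatisation); the carbocycle is the original arene ring, so no ring closure is needed.
5. C9 dibromide from hexa-1,5-diyne (C-methylation, carboalumination/CH2O, hydrozirconation/NBS, Appel). Ring order: carbocycle elaborated first, preformed lactone attached last.

Assumption: the (S,R,R)-Feringa phosphoramidite is taken to give the (R)-methyl adduct in step 8; if the sense is opposite, its enantiomer is used.

**Route**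

Step 1
Reactants: 1 catechol
Product: 2 1,2-dimethoxybenzene
Conditions: MeI (2.5 eq), K2CO3, acetone, reflux
Reagents that add atoms: iodomethane CI
Why: Williamson ether synthesis of both phenolic OH groups; no stereocentre.

Step 2
Reactants: 2 1,2-dimethoxybenzene
Product: 5 2,3-dimethoxyphenol, via 2,3-dimethoxyphenyllithium 3 (not isolated), via dimethyl 2,3-dimethoxyphenylboronate 4 (not isolated)
Conditions: n-BuLi, TMEDA, THF, 0 °C→rt; B(OMe)3, −78 °C→rt; AcOH, 30% H2O2, 0 °C→rt
Reagents that add atoms: hydrogen peroxide OO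
Why: Directed ortho-metalation next to OMe, borylation and oxidative C–B to C–O conversion give the 1,2,3-trioxygenated arene.

Step 3
Reactants: 5 2,3-dimethoxyphenol
Product: 7 2,3,4,4-tetramethoxycyclohexa-2,5-dien-1-one, via 2,3,4-trimethoxyphenol 6 (not isolated)
Conditions: PhI(OAc)2 (2.1 eq), MeOH, 0 °C
Reagents that add atoms: methanol CO
Why: Hypervalent-iodine oxidative dearomatisation, in which two successive phenol oxidations with methanol capture at the free para position give the p-quinone monoketal.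

Step 4
Reactants: 8 hexa-1,5-diyne
Product: 10 hepta-1,5-diyne, via hexa-1,5-diyn-1-yllithium 9 (not isolated)
Conditions: 8 (3 eq), n-BuLi (1 eq), THF, −78 °C; MeI, DMPU, −78 °C→rt; excess 8 distilled off and reused
Reagents that add atoms: iodomethane CI
Why: Acetylide alkylation, where monolithiation of the diyne used in excess keeps double methylation low and gives the unsymmetrical diyne.

Step 5
Reactants: 10 hepta-1,5-diyne
Product: 13 (E)-3-methyloct-2-en-6-yn-1-ol, via alkenyldimethylalane 11 (not isolated), via lithium alkenylalanate 12 (not isolated)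
Conditions: Me3Al (2 eq), Cp2ZrCl2 (20 mol%), CH2Cl2, 0 °C→rt; n-BuLi, −78 °C; (CH2O)n, THF, rt
Reagents that add atoms: trimethylaluminium C[Al](C)C; formaldehyde (as paraformaldehyde) C=O
Why: Negishi Zr-catalysed carboalumination adds Me–Al syn across the terminal alkyne only (Me on the internal carbon), and the alanate is hydroxymethylated with retention, which sets the 2E olefin.

Step 6
Reactants: 13 (E)-3-methyloct-2-en-6-yn-1-ol
Product: 15 (2E,6E)-7-bromo-3-methylocta-2,6-dien-1-ol, via alkenylzirconocene alkoxide 14 (not isolated)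
Conditions: Cp2Zr(H)Cl (2.5 eq), THF, rt→40 °C; NBS, 0 °C
Reagents that add atoms: N-bromosuccinimide BrN1C(=O)CCC1=O
Why: Schwartz hydrozirconation (first equivalent consumed by the OH) adds H–Zr syn and, after equilibration with excess reagent, places Zr on the less hindered methyl-bearing carbon; bromination with retention gives the (E)-vinyl bromide.

Step 7
Reactants: 15 (2E,6E)-7-bromo-3-methylocta-2,6-dien-1-ol
Product: 16 (2E,6E)-1,7-dibromo-3-methylocta-2,6-diene
Conditions: CBr4, PPh3, CH2Cl2, 0 °C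
Reagents that add atoms: tetrabromomethane BrC(Br)(Br)Br
Why: Appel reaction converts the primary allylic alcohol into the bromide by SN2 without touching either olefin geometry or the vinyl bromide.

Step 8
Reactants: 7 2,3,4,4-tetramethoxycyclohexa-2,5-dien-1-one; 16 (2E,6E)-1,7-dibromo-3-methylocta-2,6-diene
Product: 18 (5R,6R)-6-[(2E,6E)-7-bromo-3-methylocta-2,6-dien-1-yl]-2,3,4,4-tetramethoxy-5-methylcyclohex-2-en-1-one, via methylzinc enolate 17 (not isolated)
Conditions: Me2Zn (1.1 eq), Cu(OTf)2 (2 mol%), (S,R,R)-Feringa phosphoramidite (4 mol%), toluene, −25 °C; then 16 (1.3 eq), HMPA, THF, 0 °C→rt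
Reagents that add atoms: dimethylzinc C[Zn]C
Why: Cu/phosphoramidite-catalysed asymmetric conjugate addition of Me2Zn to the only unsubstituted enone sets C5 (R) by ligand control, and the zinc enolate is alkylated in HMPA at the primary allylic carbon anti to the new methyl, giving the trans (5R,6R) ketone (tandem conjugate addition–enolate alkylation).

Step 9
Reactants: 18 (5R,6R)-6-[(2E,6E)-7-bromo-3-methylocta-2,6-dien-1-yl]-2,3,4,4-tetramethoxy-5-methylcyclohex-2-en-1-one
Product: 20 (4R,5R,6R)-5-[(2E,6E)-7-bromo-3-methylocta-2,6-dien-1-yl]-4-hydroxy-2,3-dimethoxy-6-methylcyclohex-2-en-1-one, via alcohol ketal 19 (not isolated)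
Conditions: L-Selectride, THF, −78 °C; then 1 M aq HCl, THF, 0 °C
Reagents that add atoms: water O
Why: The bulky hydride attacks the carbonyl 1,2 from the face opposite the adjacent side chain (OH cis to the chain), and the acid quench hydrolyses the activated ketal to the β-methoxy enone (ketal hydrolysis), the α-methyl centre staying in its more stable trans arrangement.

Step 10
Reactants: 21 (S)-5-(hydroxymethyl)dihydrofuran-2(3H)-one
Product: 22 (S)-5-{[(tert-butyldimethylsilyl)oxy]methyl}dihydrofuran-2(3H)-one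
Conditions: TBSCl, imidazole, DMF, rt
Reagents that add atoms: tert-butyldimethylsilyl chloride CC(C)(C)[Si](C)(C)Cl
Why: Silyl protection of the primary alcohol supplies the bulky γ-substituent that will steer the enolate alkylation; the stereocentre is untouched.

Step 11
Reactants: 22 (S)-5-{[(tert-butyldimethylsilyl)oxy]methyl}dihydrofuran-2(3H)-one
Product: 24 (3R,5S)-5-{[(tert-butyldimethylsilyl)oxy]methyl}-3-methyldihydrofuran-2(3H)-one, via lithium lactone enolate 23 (not isolated)
Conditions: LDA (commercial solution, 1.05 eq), THF, −78 °C; MeI (3 eq), −78 °C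
Reagents that add atoms: iodomethane CI
Why: Lactone enolate alkylation, in which MeI approaches anti to the γ-CH2OTBS group and gives the trans (3R,5S) lactone (about 9:1, minor cis isomer removed by chromatography).

Step 12
Reactants: 24 (3R,5S)-5-{[(tert-butyldimethylsilyl)oxy]methyl}-3-methyldihydrofuran-2(3H)-one
Product: 25 (3R,5S)-5-(bromomethyl)-3-methyldihydrofuran-2(3H)-one
Conditions: Ph3PBr2 (commercial, 1.3 eq), CH2Cl2, rt
Reagents that add atoms: dibromotriphenylphosphorane BrP(Br)(c1ccccc1)(c1ccccc1)c1ccccc1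
Why: Direct silyl ether to bromide conversion with Ph3PBr2 (oxyphosphonium formation, SN2 by bromide at the primary carbon) under neutral conditions that do not epimerise the α-centre.

Step 13
Reactants: 20 (4R,5R,6R)-5-[(2E,6E)-7-bromo-3-methylocta-2,6-dien-1-yl]-4-hydroxy-2,3-dimethoxy-6-methylcyclohex-2-en-1-one; 25 (3R,5S)-5-(bromomethyl)-3-methyldihydrofuran-2(3H)-one
Product: 26 (4R,5R,6R)-4-hydroxy-2,3-dimethoxy-6-methyl-5-{(2E,6E)-3,7-dimethyl-8-[(2S,4R)-4-methyl-5-oxooxolan-2-yl]octa-2,6-dien-1-yl}cyclohex-2-en-1-one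
Conditions: NiBr2·glyme (10 mol%), dtbbpy (10 mol%), NaI (0.5 eq), Mn powder (3 eq), DMA, 25 °C; 25 (1.5 eq)
Reagents that add atoms: none
Why: Nickel-catalysed reductive cross-electrophile coupling, in which Ni(0) inserts into the alkenyl bromide with retention of E geometry and the primary radical from 25 (via the iodide) is captured at nickel before C–C reductive elimination; Mn instead of Zn avoids an organozinc that would open the lactone by β-elimination, and no stereocentre sits at the radical carbon, so all five are carried through.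

**Compound list**
1 | catechol | Oc1ccccc1O | starting material
2 | 1,2-dimethoxybenzene | COc1ccccc1OC | intermediate
3 | 2,3-dimethoxyphenyllithium | [Li]c1cccc(OC)c1OC | intermediate
4 | dimethyl 2,3-dimethoxyphenylboronate | COB(OC)c1cccc(OC)c1OC | intermediate
5 | 2,3-dimethoxyphenol | COc1cccc(O)c1OC | intermediate
6 | 2,3,4-trimethoxyphenol | COc1ccc(O)c(OC)c1OC | intermediate
7 | 2,3,4,4-tetramethoxycyclohexa-2,5-dien-1-one | COC1=C(OC)C(OC)(OC)C=CC1=O | intermediate
8 | hexa-1,5-diyne | C#CCCC#C | starting material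
9 | hexa-1,5-diyn-1-yllithium | [Li]C#CCCC#C | intermediate
10 | hepta-1,5-diyne | CC#CCCC#C | intermediate
11 | (E)-dimethyl(2-methylhept-1-en-5-yn-1-yl)alane | C[Al](C)/C=C(\C)CCC#CC | intermediate
12 | lithium (E)-butyldimethyl(2-methylhept-1-en-5-yn-1-yl)alanate | [Li+].CCCC[Al-](C)(C)/C=C(\C)CCC#CC | intermediate
13 | (E)-3-methyloct-2-en-6-yn-1-ol | OC/C=C(\C)CCC#CC | intermediate
14 | O,C7-bis(chlorozirconocene) derivative of (2E,6E)-3-methylocta-2,6-dien-1-ol | Cl[Zr](C1C=CC=C1)(C1C=CC=C1)OC/C=C(\C)CC/C=C(\C)[Zr](Cl)(C1C=CC=C1)C1C=CC=C1 | intermediate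
15 | (2E,6E)-7-bromo-3-methylocta-2,6-dien-1-ol | OC/C=C(\C)CC/C=C(\C)Br | intermediate
16 | (2E,6E)-1,7-dibromo-3-methylocta-2,6-diene | BrC/C=C(\C)CC/C=C(\C)Br | intermediate
17 | methylzinc (R)-4,4,5,6-tetramethoxy-3-methylcyclohexa-1,5-dien-1-olate | COC1=C(OC)C(O[Zn]C)=C[C@@H](C)C1(OC)OC | intermediate
18 | (5R,6R)-6-[(2E,6E)-7-bromo-3-methylocta-2,6-dien-1-yl]-2,3,4,4-tetramethoxy-5-methylcyclohex-2-en-1-one | COC1=C(OC)C(=O)[C@H](C/C=C(\C)CC/C=C(\C)Br)[C@@H](C)C1(OC)OC | intermediate
19 | (1R,5R,6R)-6-[(2E,6E)-7-bromo-3-methylocta-2,6-dien-1-yl]-2,3,4,4-tetramethoxy-5-methylcyclohex-2-en-1-ol | COC1=C(OC)[C@H](O)[C@H](C/C=C(\C)CC/C=C(\C)Br)[C@@H](C)C1(OC)OC | intermediate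
20 | (4R,5R,6R)-5-[(2E,6E)-7-bromo-3-methylocta-2,6-dien-1-yl]-4-hydroxy-2,3-dimethoxy-6-methylcyclohex-2-en-1-one | COC1=C(OC)[C@H](O)[C@H](C/C=C(\C)CC/C=C(\C)Br)[C@@H](C)C1=O | intermediate
21 | (S)-5-(hydroxymethyl)dihydrofuran-2(3H)-one | OC[C@@H]1CCC(=O)O1 | starting material
22 | (S)-5-{[(tert-butyldimethylsilyl)oxy]methyl}dihydrofuran-2(3H)-one | CC(C)(C)[Si](C)(C)OC[C@@H]1CCC(=O)O1 | intermediate
23 | lithium enolate of 22 | CC(C)(C)[Si](C)(C)OC[C@@H]1CC=C(O[Li])O1 | intermediate
24 | (3R,5S)-5-{[(tert-butyldimethylsilyl)oxy]methyl}-3-methyldihydrofuran-2(3H)-one | CC(C)(C)[Si](C)(C)OC[C@@H]1C[C@@H](C)C(=O)O1 | intermediate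
25 | (3R,5S)-5-(bromomethyl)-3-methyldihydrofuran-2(3H)-one | BrC[C@@H]1C[C@@H](C)C(=O)O1 | intermediate
26 | (4R,5R,6R)-4-hydroxy-2,3-dimethoxy-6-methyl-5-{(2E,6E)-3,7-dimethyl-8-[(2S,4R)-4-methyl-5-oxooxolan-2-yl]octa-2,6-dien-1-yl}cyclohex-2-en-1-one | COC1=C(OC)[C@H](O)[C@H](C/C=C(\C)CC/C=C(\C)C[C@@H]2C[C@@H](C)C(=O)O2)[C@@H](C)C1=O | target

**Totals and risks**

Total step count: 13. Longest linear sequence: 7 steps (steps 4, 5, 6, 7, 8, 9, 13 from hexa-1,5-diyne).

Most likely to fail:

Step 13 (final radical coupling on the unprotected hydroxy-enone). The fallback sets out from 15 and makes the same Csp3–Csp2 bond earlier, where the only other functional group is a primary alcohol. 15 and 25 are joined under silyl-radical halogen-abstraction Ni/photoredox conditions ((TMS)3SiH, Ir photocatalyst, NiCl2·dtbbpy, Na2CO3, DME, blue LEDs) to give (3R,5S)-5-[(2E,6E)-8-hydroxy-2,6-dimethylocta-2,6-dien-1-yl]-3-methyldihydrofuran-2(3H)-one F4. Appel bromination gives (3R,5S)-5-[(2E,6E)-8-bromo-2,6-dimethylocta-2,6-dien-1-yl]-3-methyldihydrofuran-2(3H)-one F5. The tandem conjugate addition/alkylation of 7 (through 17) with F5 gives (5R,6R)-6-{(2E,6E)-3,7-dimethyl-8-[(2S,4R)-4-methyl-5-oxooxolan-2-yl]octa-2,6-dien-1-yl}-2,3,4,4-tetramethoxy-5-methylcyclohex-2-en-1-one F6. L-Selectride at −78 °C (ketone faster than lactone) gives in the flask (1R,5R,6R)-6-{(2E,6E)-3,7-dimethyl-8-[(2S,4R)-4-methyl-5-oxooxolan-2-yl]octa-2,6-dien-1-yl}-2,3,4,4-tetramethoxy-5-methylcyclohex-2-en-1-ol F7, and the acid quench brings the route back at 26.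

Step 8 (sluggish zinc enolate allylation, or Cu-mediated methylation of the allylic bromide). The fallback sets out from 7. The conjugate addition is run as before, but enolate 17 is trapped with TMSCl and isolated as (R)-trimethyl[(4,4,5,6-tetramethoxy-3-methylcyclohexa-1,5-dien-1-yl)oxy]silane F2. MeLi in THF at 0 °C then releases lithium (R)-4,4,5,6-tetramethoxy-3-methylcyclohexa-1,5-dien-1-olate F3, free of copper and zinc. F3 is alkylated with 16 (HMPA, −78→−20 °C) and the route is rejoined at 18.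

Step 3 (ortho attack at the OMe-bearing carbon instead of para attack). The fallback sets out from 5. NBS in MeCN at 0 °C brominates para to the OH to give 4-bromo-2,3-dimethoxyphenol F1. Cu-catalysed methoxylation (NaOMe, CuI, MeOH/DMF, 110 °C) then gives 6 as an isolated compound. A single oxidation of this para-methoxyphenol with PhI(OAc)2 (1.1 eq) in MeOH brings the route back at 7.

**Further compounds**
F1 | step 3 | 4-bromo-2,3-dimethoxyphenol | Oc1ccc(Br)c(OC)c1OC
F2 | step 8 | (R)-trimethyl[(4,4,5,6-tetramethoxy-3-methylcyclohexa-1,5-dien-1-yl)oxy]silane | COC1=C(OC)C(O[Si](C)(C)C)=C[C@@H](C)C1(OC)OC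
F3 | step 8 | lithium (R)-4,4,5,6-tetramethoxy-3-methylcyclohexa-1,5-dien-1-olate | COC1=C(OC)C(O[Li])=C[C@@H](C)C1(OC)OC
F4 | step 13 | (3R,5S)-5-[(2E,6E)-8-hydroxy-2,6-dimethylocta-2,6-dien-1-yl]-3-methyldihydrofuran-2(3H)-one | OC/C=C(\C)CC/C=C(\C)C[C@@H]1C[C@@H](C)C(=O)O1
F5 | step 13 | (3R,5S)-5-[(2E,6E)-8-bromo-2,6-dimethylocta-2,6-dien-1-yl]-3-methyldihydrofuran-2(3H)-one | BrC/C=C(\C)CC/C=C(\C)C[C@@H]1C[C@@H](C)C(=O)O1
F6 | step 13 | (5R,6R)-6-{(2E,6E)-3,7-dimethyl-8-[(2S,4R)-4-methyl-5-oxooxolan-2-yl]octa-2,6-dien-1-yl}-2,3,4,4-tetramethoxy-5-methylcyclohex-2-en-1-one | COC1=C(OC)C(=O)[C@H](C/C=C(\C)CC/C=C(\C)C[C@@H]2C[C@@H](C)C(=O)O2)[C@@H](C)C1(OC)OC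
F7 | step 13 | (1R,5R,6R)-6-{(2E,6E)-3,7-dimethyl-8-[(2S,4R)-4-methyl-5-oxooxolan-2-yl]octa-2,6-dien-1-yl}-2,3,4,4-tetramethoxy-5-methylcyclohex-2-en-1-ol | COC1=C(OC)[C@H](O)[C@H](C/C=C(\C)CC/C=C(\C)C[C@@H]2C[C@@H](C)C(=O)O2)[C@@H](C)C1(OC)OC
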